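**Assumption:** the target is taken exactly as drawn, (3S,4R,6S)-3,4,6-trimethyl-6-[(2R)-2-methyl-10-phenyldecyl]-1,2-dioxan-3-ol; its hemiketal carbon C3 is treated as equilibrating by ring–chain tautomerism to the drawn, anomerically favoured configuration.

## Retrosynthetic overview

1. The only ring is closed last: the 1,2-dioxan-3-ol is the cyclic hemiketal of a γ-hydroperoxy methyl ketone, whose C6–OO bond comes from cobalt-mediated Markovnikov O2 addition to a 1,1-disubstituted alkene.
2. Key C–C bond C5–C6 (ring numbering): palladium-catalysed coupling of a zinc homoenolate (ester β-carbon made nucleophilic) with an alkenyl triflate (a former ketone carbon); the homoenolate brings C4 with it.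
3. The alkenyl triflate comes from a methyl ketone, itself made from a terpene acid (side-chain stereocentre) by MeLi addition and chain extension by cross-metathesis/hydrogenation.
4. Stereocentres: C2′ and C4 are bought in, C3 is thermodynamic, and C6 is not controlled — its two epimers are separated after the peroxidation.

## Route

Step 1
Reactants: 1 (R)-citronellic acid [(3R)-3,7-dimethyloct-6-enoic acid]
Product: 2 (4R)-4,8-dimethylnon-7-en-2-one
Conditions: MeLi (2.3 equiv), Et2O, 0 °C to rt; poured into cold 1 M HCl
Reagents that add atoms: methyllithium, C[Li]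
Why: Carboxylic acid to methyl ketone with MeLi works because the lithium carboxylate takes up one MeLi to give a dilithium gem-diolate that resists further addition and collapses to the ketone only on acidic quench, and the stereocentre, β to the carbonyl, is not touched.

Step 2
Reactants: 2 (4R)-4,8-dimethylnon-7-en-2-one; 3 6-phenylhex-1-ene
Product: 5 (4R)-4-methyl-12-phenyldodecan-2-one, via unsaturated ketone 4 (not isolated)
Conditions: 3 (3 equiv), second-generation Grubbs catalyst (3 mol%), CH2Cl2, 40 °C; then EtOAc, Pd/C (10 wt%), H2 (1 atm), rt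
Reagents that add atoms: none
Why: Olefin cross-metathesis of the prenyl-type alkene with excess terminal alkene is driven by loss of volatile 2-methylpropene, and heterogeneous hydrogenation then saturates the new disubstituted alkene (E/Z irrelevant) without touching ketone, arene or the stereocentre.

Step 3
Reactants: 5 (4R)-4-methyl-12-phenyldodecan-2-one
Product: 7 (4R)-4-methyl-12-phenyldodec-1-en-2-yl trifluoromethanesulfonate, via lithium enolate 6 (not isolated)
Conditions: LiN(i-Pr)2 (1.1 equiv), THF, −78 °C; then PhNTf2 (1.15 equiv), −78 to 0 °C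
Reagents that add atoms: N-phenylbis(trifluoromethanesulfonimide), O=S(=O)(N(c1ccccc1)S(=O)(=O)C(F)(F)F)C(F)(F)F
Why: Kinetic enolate formation and O-triflation (enol triflate synthesis) works because the amide base removes a proton from the unhindered methyl group rather than the β-branched methylene and PhNTf2 traps the terminal enolate on oxygen; no stereocentre is made or disturbed.

Step 4
Reactants: 7 (4R)-4-methyl-12-phenyldodec-1-en-2-yl trifluoromethanesulfonate; 8 methyl (2S)-3-bromo-2-methylpropanoate
Product: 10 methyl (2R,6R)-2,6-dimethyl-4-methylidene-14-phenyltetradecanoate, via zinc homoenolate 9 (not isolated)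
Conditions: 8 (1.6 equiv), Zn dust (I2-activated), LiCl, THF, 50 °C; then 7, Pd(PPh3)4 (5 mol%), THF, 50 °C
Reagents that add atoms: none
Why: Negishi cross-coupling of a zinc homoenolate: zinc insertion makes the ester β-carbon nucleophilic without disturbing the adjacent α-stereocentre (covalent C–Zn bond, no enolisation), and zerovalent palladium joins it to the triflate-bearing former carbonyl carbon, so two normally electrophilic carbons (C5 and C6 of the target) are bonded and C4 arrives with its configuration from 8 (the descriptor changes from S to R only through CIP priorities).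

Step 5
Reactants: 10 methyl (2R,6R)-2,6-dimethyl-4-methylidene-14-phenyltetradecanoate
Product: 12 (3R,7R)-3,7-dimethyl-5-methylidene-15-phenylpentadecan-2-one, via Weinreb amide 11 (not isolated)
Conditions: MeNH(OMe)·HCl (1.5 equiv), i-PrMgCl (3.0 equiv), THF, −20 °C; then MeMgCl (2.5 equiv), −20 to 0 °C; cold 1 M HCl quench
Reagents that add atoms: methylmagnesium chloride, C[Mg]Cl
Why: Weinreb ketone synthesis run in one flask: the chloromagnesium amide of N,O-dimethylhydroxylamine aminolyses the ester and MeMgCl adds only once because the chelated tetrahedral adduct survives until the quench, so the α-stereocentre never sits beside a free ketone under basic conditions.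

Step 6
Reactants: 12 (3R,7R)-3,7-dimethyl-5-methylidene-15-phenylpentadecan-2-one
Product: 15 (3S,4R,6S)-3,4,6-trimethyl-6-[(2R)-2-methyl-10-phenyldecyl]-1,2-dioxan-3-ol, via silyl peroxide 13 (not isolated), via hydroperoxy ketone 14 (not isolated)
Conditions: Co(thd)2 (10 mol%; thd = 2,2,6,6-tetramethylheptane-3,5-dionate), Et3SiH (2 equiv), O2 (1 atm), ClCH2CH2Cl, rt; then HF·pyridine, THF, 0 °C; SiO2 chromatography
Reagents that add atoms: dioxygen, O=O
Why: Mukaiyama–Isayama hydroperoxysilylation then peroxyhemiketal closure: cobalt hydride delivers H to the CH2 terminus, the tertiary radical captures O2 and is silylated, fluoride frees the hydroperoxide and it adds to the γ-ketone to close the 1,2-dioxane; C3 settles thermodynamically (axial anomeric OH, equatorial C4 methyl), C4 is untouched under these neutral conditions, and C6 is not controlled (about 1:1), so the 6S epimer (side chain cis to the C4 methyl) is separated from its 6R ring diastereomer by chromatography.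

## Compound list

1 | (R)-citronellic acid [(3R)-3,7-dimethyloct-6-enoic acid] | C[C@H](CCC=C(C)C)CC(=O)O | starting material
2 | (4R)-4,8-dimethylnon-7-en-2-one | C[C@H](CCC=C(C)C)CC(C)=O | intermediate
3 | 6-phenylhex-1-ene | C=CCCCCc1ccccc1 | starting material
4 | (4R)-4-methyl-12-phenyldodec-7-en-2-one (E/Z mixture) | C[C@H](CCC=CCCCCc1ccccc1)CC(C)=O | intermediate
5 | (4R)-4-methyl-12-phenyldodecan-2-one | C[C@H](CCCCCCCCc1ccccc1)CC(C)=O | intermediate
6 | lithium (4R)-4-methyl-12-phenyldodec-1-en-2-olate | C[C@H](CCCCCCCCc1ccccc1)CC(=C)O[Li] | intermediate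
7 | (4R)-4-methyl-12-phenyldodec-1-en-2-yl trifluoromethanesulfonate | C[C@H](CCCCCCCCc1ccccc1)CC(=C)OS(=O)(=O)C(F)(F)F | intermediate
8 | methyl (2S)-3-bromo-2-methylpropanoate | BrC[C@@H](C)C(=O)OC | starting material
9 | bromo[(2S)-3-methoxy-2-methyl-3-oxopropyl]zinc | Br[Zn]C[C@@H](C)C(=O)OC | intermediate
10 | methyl (2R,6R)-2,6-dimethyl-4-methylidene-14-phenyltetradecanoate | C[C@H](CCCCCCCCc1ccccc1)CC(=C)C[C@@H](C)C(=O)OC | intermediate
11 | (2R,6R)-N-methoxy-N,2,6-trimethyl-4-methylidene-14-phenyltetradecanamide | C[C@H](CCCCCCCCc1ccccc1)CC(=C)C[C@@H](C)C(=O)N(C)OC | intermediate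
12 | (3R,7R)-3,7-dimethyl-5-methylidene-15-phenylpentadecan-2-one | C[C@H](CCCCCCCCc1ccccc1)CC(=C)C[C@@H](C)C(C)=O | intermediate
13 | (3R,5S,7R)-3,5,7-trimethyl-15-phenyl-5-(triethylsilylperoxy)pentadecan-2-one (formed with its 5R epimer) | C[C@H](CCCCCCCCc1ccccc1)C[C@@](OO[Si](CC)(CC)CC)(C)C[C@@H](C)C(C)=O | intermediate
14 | (3R,5S,7R)-5-hydroperoxy-3,5,7-trimethyl-15-phenylpentadecan-2-one | C[C@H](CCCCCCCCc1ccccc1)C[C@@](OO)(C)C[C@@H](C)C(C)=O | intermediate
15 | (3S,4R,6S)-3,4,6-trimethyl-6-[(2R)-2-methyl-10-phenyldecyl]-1,2-dioxan-3-ol | C[C@H](CCCCCCCCc1ccccc1)C[C@@]1(C)C[C@@H](C)[C@@](C)(O)OO1 | target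

## Step count and risks

Total steps: 6. Longest linear sequence: 6 (1 → 2 → 5 → 7 → 10 → 12 → 15).

**Step 6 (most likely to fail).** The radical O2 capture gives both C6 epimers, so at most about half the material is the target. The two hemiketals may also be hard to separate or may streak through ring–chain tautomerism, and over-reduction to the tertiary alcohol can erode yield. Fallback, setting out from crude 13 and returning at 15: instead of fluoride, treat crude 13 with MeOH and catalytic TsOH·H2O (0 °C to rt). Desilylation, cyclisation and ketalisation then give the non-tautomerising methyl peroxyketal (3S,4R,6S)-3-methoxy-3,4,6-trimethyl-6-[(2R)-2-methyl-10-phenyldecyl]-1,2-dioxane F1 together with its C6 epimer. These are separated as stable ketals, and F1 is hydrolysed (THF/H2O, catalytic HCl, 0 °C) to 15.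

**Step 4.** Zinc insertion into the bromide may be sluggish, and coupling at the hindered 1,1-disubstituted triflate may be slow enough for β-hydride elimination or alkene migration to compete. Fallback, setting out from 7 and returning at 12, which makes the C4–C5 bond instead:
- Kumada coupling of 7 with Me3SiCH2MgCl (Pd(PPh3)4, THF) gives the allylsilane trimethyl[(4R)-4-methyl-2-methylidene-12-phenyldodecyl]silane F2.
- Organo-SOMO α-allylation of propanal (in excess) with F2 forms the C4–C5 bond and sets C4 by catalyst control, giving (2R,6R)-2,6-dimethyl-4-methylidene-14-phenyltetradecanal F3. Conditions: 5-benzyl-2-tert-butyl-3-methylimidazolidin-4-one·CF3CO2H (20 mol%, the enantiomer that delivers the 2R aldehyde, to be confirmed on a model), (NH4)2Ce(NO3)6 (2 equiv), NaHCO3, DME, −20 °C.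
- MeMgBr addition gives (3R,7R)-3,7-dimethyl-5-methylidene-15-phenylpentadecan-2-ol F4 (both C2 epimers), and Dess–Martin oxidation rejoins the route at 12.

**Step 3.** Deprotonation may not be fully regioselective, giving internal enol triflates that carry through as isomeric coupling products. Fallback, setting out from 5 and returning at 10:
- Condense 5 with 2,4,6-triisopropylbenzenesulfonohydrazide to the hydrazone N'-[(4R)-4-methyl-12-phenyldodecan-2-ylidene]-2,4,6-tri(propan-2-yl)benzenesulfonohydrazide F5.
- Shapiro reaction (n-BuLi 2.2 equiv, THF/TMEDA, −78 to 0 °C) metallates only the methyl side and, after loss of N2 and sulfinate, gives the vinyllithium [(4R)-4-methyl-12-phenyldodec-1-en-2-yl]lithium F6 (not isolated).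
- Iodine quench gives (4R)-2-iodo-4-methyl-12-phenyldodec-1-ene F7, which takes the place of 7 in step 4 and gives 10.

## Further compounds

F1 | step 6 | (3S,4R,6S)-3-methoxy-3,4,6-trimethyl-6-[(2R)-2-methyl-10-phenyldecyl]-1,2-dioxane | C[C@H](CCCCCCCCc1ccccc1)C[C@@]1(C)C[C@@H](C)[C@@](C)(OC)OO1
F2 | step 4 | trimethyl[(4R)-4-methyl-2-methylidene-12-phenyldodecyl]silane | C[C@H](CCCCCCCCc1ccccc1)CC(=C)C[Si](C)(C)C
F3 | step 4 | (2R,6R)-2,6-dimethyl-4-methylidene-14-phenyltetradecanal | C[C@H](CCCCCCCCc1ccccc1)CC(=C)C[C@@H](C)C=O
F4 | step 4 | (3R,7R)-3,7-dimethyl-5-methylidene-15-phenylpentadecan-2-ol (both C2 epimers) | C[C@H](CCCCCCCCc1ccccc1)CC(=C)C[C@@H](C)C(C)O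
F5 | step 3 | N'-[(4R)-4-methyl-12-phenyldodecan-2-ylidene]-2,4,6-tri(propan-2-yl)benzenesulfonohydrazide | C[C@H](CCCCCCCCc1ccccc1)CC(C)=NNS(=O)(=O)c1c(C(C)C)cc(C(C)C)cc1C(C)C
F6 | step 3 | [(4R)-4-methyl-12-phenyldodec-1-en-2-yl]lithium | C[C@H](CCCCCCCCc1ccccc1)CC(=C)[Li]
F7 | step 3 | (4R)-2-iodo-4-methyl-12-phenyldodec-1-ene | C[C@H](CCCCCCCCc1ccccc1)CC(I)=C
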